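**Retrosynthetic overview** (germacrane numbering: C1=C10 olefin, C3 angelate, C4–C5 epoxide, C6 acetate, C7 isopropyl)
1. The ten-membered carbocycle is closed last, at the sp3–sp2 bond C9–C10, from a seco vinyl iodide/terminal alkene that already carries all five stereocenters.
2. The oxirane (the first ring formed) comes from hydroxyl-directed epoxidation of the C6 allylic alcohol.
3. C6–C7 comes from a chiral phosphoric acid-catalysed anti-allylboration of a C6 enal with an (E)-γ-isopropyl allylboronate.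
4. C2–C3 comes from a chiral phosphoric acid-catalysed propargylation of the achiral C5 enal (first stereocenter); the methyl alkyne then gives the (E)-vinyl iodide.
5. The angelate goes on C3–OH early; the acetate goes on C6–OH after epoxidation.

Assumption: methyl but-2-yn-1-yl carbonate, (2E)-4-acetoxy-2-methylbut-2-enal and the (E)-3-methylbut-1-enyl pinacol boronate are taken as catalogue chemicals; "TRIP" is 3,3'-bis(2,4,6-triisopropylphenyl)-1,1'-binaphthyl-2,2'-diyl hydrogen phosphate.

**Step 1**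
Reactants: 1 methyl but-2-yn-1-yl carbonate
Product: 2 2-(buta-2,3-dien-2-yl)-4,4,5,5-tetramethyl-1,3,2-dioxaborolane
Conditions: B2pin2, CuCl (5 mol%), Xantphos (5 mol%), KOtBu (10 mol%), THF, rt
Reagents that add atoms: bis(pinacolato)diboron, CC1(C)OB(OC1(C)C)B1OC(C)(C)C(C)(C)O1
Why: Copper-catalysed SN2' borylation of a propargylic carbonate (borylcupration, then β-elimination of the carbonate) gives the achiral 1-methylallenyl boronate with boron on the methyl-bearing carbon.

**Step 2**
Reactants: 3 (2E)-4-acetoxy-2-methylbut-2-enal; 2 2-(buta-2,3-dien-2-yl)-4,4,5,5-tetramethyl-1,3,2-dioxaborolane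
Product: 5 (2E,4R)-4-hydroxy-3-methyloct-2-en-6-yn-1-yl acetate, via pinacol borate ester 4 (not isolated)
Conditions: (R)-TRIP (10 mol%), 4 Å MS, toluene, −20 °C; aq NaHCO3 work-up
Reagents that add atoms: none
Why: Chiral phosphoric acid-catalysed propargylation (allenylboration through a closed six-membered SE2' transition state, the acid hydrogen-bonded to a boronate oxygen and the formyl C–H) attacks the Re face, as expected for (R)-TRIP by analogy with reported aldehyde allyl- and propargylborations, and sets the first stereocenter (4R, the future C3).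

**Step 3**
Reactants: 5 (2E,4R)-4-hydroxy-3-methyloct-2-en-6-yn-1-yl acetate
Product: 6 (2E,4R)-1-acetoxy-3-methyloct-2-en-6-yn-4-yl (2Z)-2-methylbut-2-enoate
Conditions: angelic acid, 2,4,6-trichlorobenzoyl chloride, Et3N, toluene, rt; then 5, 75 °C (no DMAP)
Reagents that add atoms: angelic acid ((2Z)-2-methylbut-2-enoic acid), C/C=C(/C)C(=O)O
Why: Yamaguchi mixed-anhydride esterification without a nucleophilic catalyst acylates the secondary alcohol with retention and without Z-to-E isomerisation of the angelate.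

**Step 4**
Reactants: 6 (2E,4R)-1-acetoxy-3-methyloct-2-en-6-yn-4-yl (2Z)-2-methylbut-2-enoate
Product: 8 (2E,4R,6E)-1-acetoxy-7-iodo-3-methylocta-2,6-dien-4-yl (2Z)-2-methylbut-2-enoate, via alkenylzirconocene chloride 7 (not isolated)
Conditions: Cp2Zr(H)Cl (1.6 equiv), THF, rt to 40 °C; then I2, 0 °C
Reagents that add atoms: iodine, II
Why: Hydrozirconation/iodination: syn addition of Zr–H equilibrates to put zirconium on the less hindered methyl-bearing alkyne carbon, and iodinolysis with retention gives the (E)-2-iodoalkene; the esters survive the short exposure.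

**Step 5**
Reactants: 8 (2E,4R,6E)-1-acetoxy-7-iodo-3-methylocta-2,6-dien-4-yl (2Z)-2-methylbut-2-enoate
Product: 9 (2E,4R,6E)-1-hydroxy-7-iodo-3-methylocta-2,6-dien-4-yl (2Z)-2-methylbut-2-enoate
Conditions: K2CO3 (0.2 equiv), MeOH, 0 °C
Reagents that add atoms: none
Why: Chemoselective transesterification removes the unhindered primary allylic acetate far faster than the hindered, conjugated secondary angelate, and acyl migration across the E-olefin is geometrically impossible.

**Step 6**
Reactants: 9 (2E,4R,6E)-1-hydroxy-7-iodo-3-methylocta-2,6-dien-4-yl (2Z)-2-methylbut-2-enoate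
Product: 10 (2E,4R,6E)-7-iodo-3-methyl-1-oxoocta-2,6-dien-4-yl (2Z)-2-methylbut-2-enoate
Conditions: MnO2 (activated, excess), CH2Cl2, rt
Reagents that add atoms: none
Why: Allylic oxidation with MnO2 gives the (E)-enal under neutral conditions without touching the vinyl iodide, the angelate or the stereocenter.

**Step 7**
Reactants: 11 4,4,5,5-tetramethyl-2-[(1E)-3-methylbut-1-en-1-yl]-1,3,2-dioxaborolane
Product: 13 4,4,5,5-tetramethyl-2-[(2E)-4-methylpent-2-en-1-yl]-1,3,2-dioxaborolane, via chloromethyl borate complex 12 (not isolated)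
Conditions: BrCH2Cl (1.05 equiv), n-BuLi, THF, −78 °C to rt
Reagents that add atoms: bromochloromethane, ClCBr
Why: Matteson homologation: chloromethyllithium adds to boron and the alkenyl group undergoes a 1,2-metallate shift with loss of chloride, giving the allylboronate with the E geometry retained.

**Step 8**
Reactants: 10 (2E,4R,6E)-7-iodo-3-methyl-1-oxoocta-2,6-dien-4-yl (2Z)-2-methylbut-2-enoate; 13 4,4,5,5-tetramethyl-2-[(2E)-4-methylpent-2-en-1-yl]-1,3,2-dioxaborolane
Product: 15 (2E,5R,6E,8S,9S)-8-hydroxy-2-iodo-6-methyl-9-(propan-2-yl)undeca-2,6,10-trien-5-yl (2Z)-2-methylbut-2-enoate, via pinacol borate ester 14 (not isolated)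
Conditions: (S)-TRIP (10 mol%), 4 Å MS, toluene, −30 to 0 °C; aq NaHCO3 work-up
Reagents that add atoms: none
Why: Chiral phosphoric acid-catalysed allylboration through a Zimmerman–Traxler chair: the (E)-γ-isopropyl boronate gives the anti relationship (future C6/C7), and (S)-TRIP directs Si-face attack (8S) under catalyst control, independent of the remote C5 center.

**Step 9**
Reactants: 15 (2E,5R,6E,8S,9S)-8-hydroxy-2-iodo-6-methyl-9-(propan-2-yl)undeca-2,6,10-trien-5-yl (2Z)-2-methylbut-2-enoate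
Product: 16 (1R,3E)-1-[(2R,3R)-3-[(1S,2S)-1-hydroxy-2-(propan-2-yl)but-3-en-1-yl]-2-methyloxiran-2-yl]-4-iodopent-3-en-1-yl (2Z)-2-methylbut-2-enoate
Conditions: mCPBA (1.1 equiv), CH2Cl2, −10 to 0 °C
Reagents that add atoms: mCPBA (3-chloroperoxybenzoic acid), OOC(=O)c1cccc(Cl)c1
Why: Henbest hydroxyl-directed epoxidation: A(1,3) strain from the cis methyl puts the carbinol hydrogen in the olefin plane, so the peracid is delivered syn to the hydroxyl and gives the threo epoxy alcohol (2R,3R oxirane); the vinyl iodide, terminal vinyl and angelate olefins react much more slowly.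

**Step 10**
Reactants: 16 (1R,3E)-1-[(2R,3R)-3-[(1S,2S)-1-hydroxy-2-(propan-2-yl)but-3-en-1-yl]-2-methyloxiran-2-yl]-4-iodopent-3-en-1-yl (2Z)-2-methylbut-2-enoate
Product: 17 (1R,3E)-1-[(2R,3R)-3-[(1S,2S)-1-acetoxy-2-(propan-2-yl)but-3-en-1-yl]-2-methyloxiran-2-yl]-4-iodopent-3-en-1-yl (2Z)-2-methylbut-2-enoate
Conditions: Ac2O, pyridine, DMAP (cat.), CH2Cl2, 0 °C to rt
Reagents that add atoms: acetic anhydride, CC(=O)OC(C)=O
Why: DMAP-catalysed acetylation of the secondary epoxy alcohol proceeds with retention, and once the C4–C5 olefin is an epoxide no allylic ester is left to ionise in the palladium step.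

**Step 11**
Reactants: 17 (1R,3E)-1-[(2R,3R)-3-[(1S,2S)-1-acetoxy-2-(propan-2-yl)but-3-en-1-yl]-2-methyloxiran-2-yl]-4-iodopent-3-en-1-yl (2Z)-2-methylbut-2-enoate
Product: 19 (1R,2R,4E,8R,9S,10R)-9-acetoxy-1,5-dimethyl-8-(propan-2-yl)-11-oxabicyclo[8.1.0]undec-4-en-2-yl (2Z)-2-methylbut-2-enoate, via B-alkyl-9-BBN borane 18 (not isolated)
Conditions: 9-BBN, THF, rt; then syringe-pump addition to Pd(dppf)Cl2 (20 mol%), AsPh3, Cs2CO3, DMF/THF/H2O, rt to 45 °C, final 1 mM
Reagents that add atoms: none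
Why: Proposed new method: a one-pot hydroboration/intramolecular B-alkyl Suzuki–Miyaura coupling that closes the ten-membered carbocycle; 9-BBN adds anti-Markovnikov only to the terminal vinyl group, palladium inserts into the C–I bond with retention, the base-activated alkylborate transmetalates through an eleven-membered palladacycle and reductive elimination forms C9–C10 with the E-trisubstituted olefin intact and no stereocenter touched, helped by high dilution and by the rigid trans-epoxide and contiguous substituents; the closest known reaction type is the B-alkyl Suzuki macrocyclisation used for twelve- to sixteen-membered rings, and I am not aware of a ten-membered carbocycle closed this way.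

**Compound list**
1 | methyl but-2-yn-1-yl carbonate | CC#CCOC(=O)OC | starting material
2 | 2-(buta-2,3-dien-2-yl)-4,4,5,5-tetramethyl-1,3,2-dioxaborolane | C=C=C(C)B1OC(C)(C)C(C)(C)O1 | intermediate
3 | (2E)-4-acetoxy-2-methylbut-2-enal | O=C/C(C)=C/COC(C)=O | starting material
4 | (2E,4R)-3-methyl-4-[(4,4,5,5-tetramethyl-1,3,2-dioxaborolan-2-yl)oxy]oct-2-en-6-yn-1-yl acetate | CC#CC[C@@H](OB1OC(C)(C)C(C)(C)O1)/C(C)=C/COC(C)=O | intermediate
5 | (2E,4R)-4-hydroxy-3-methyloct-2-en-6-yn-1-yl acetate | CC#CC[C@@H](O)/C(C)=C/COC(C)=O | intermediate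
6 | (2E,4R)-1-acetoxy-3-methyloct-2-en-6-yn-4-yl (2Z)-2-methylbut-2-enoate | C/C=C(/C)C(=O)O[C@H](CC#CC)/C(C)=C/COC(C)=O | intermediate
7 | chlorobis(cyclopentadienyl)[(2E,5R,6E)-8-acetoxy-6-methyl-5-{[(2Z)-2-methylbut-2-enoyl]oxy}octa-2,6-dien-2-yl]zirconium | C/C=C(/C)C(=O)O[C@H](C/C=C(\C)[Zr](Cl)(C1C=CC=C1)C1C=CC=C1)/C(C)=C/COC(C)=O | intermediate
8 | (2E,4R,6E)-1-acetoxy-7-iodo-3-methylocta-2,6-dien-4-yl (2Z)-2-methylbut-2-enoate | C/C=C(/C)C(=O)O[C@H](C/C=C(\C)I)/C(C)=C/COC(C)=O | intermediate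
9 | (2E,4R,6E)-1-hydroxy-7-iodo-3-methylocta-2,6-dien-4-yl (2Z)-2-methylbut-2-enoate | C/C=C(/C)C(=O)O[C@H](C/C=C(\C)I)/C(C)=C/CO | intermediate
10 | (2E,4R,6E)-7-iodo-3-methyl-1-oxoocta-2,6-dien-4-yl (2Z)-2-methylbut-2-enoate | C/C=C(/C)C(=O)O[C@H](C/C=C(\C)I)/C(C)=C/C=O | intermediate
11 | 4,4,5,5-tetramethyl-2-[(1E)-3-methylbut-1-en-1-yl]-1,3,2-dioxaborolane | CC(C)/C=C/B1OC(C)(C)C(C)(C)O1 | starting material
12 | lithium (chloromethyl)[(1E)-3-methylbut-1-en-1-yl](pinacolato)borate | [Li+].CC(C)/C=C/[B-]1(CCl)OC(C)(C)C(C)(C)O1 | intermediate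
13 | 4,4,5,5-tetramethyl-2-[(2E)-4-methylpent-2-en-1-yl]-1,3,2-dioxaborolane | CC(C)/C=C/CB1OC(C)(C)C(C)(C)O1 | intermediate
14 | (2E,5R,6E,8S,9S)-2-iodo-6-methyl-9-(propan-2-yl)-8-[(4,4,5,5-tetramethyl-1,3,2-dioxaborolan-2-yl)oxy]undeca-2,6,10-trien-5-yl (2Z)-2-methylbut-2-enoate | C/C=C(/C)C(=O)O[C@H](C/C=C(\C)I)/C(C)=C/[C@@H](OB1OC(C)(C)C(C)(C)O1)[C@H](C=C)C(C)C | intermediate
15 | (2E,5R,6E,8S,9S)-8-hydroxy-2-iodo-6-methyl-9-(propan-2-yl)undeca-2,6,10-trien-5-yl (2Z)-2-methylbut-2-enoate | C/C=C(/C)C(=O)O[C@H](C/C=C(\C)I)/C(C)=C/[C@@H](O)[C@H](C=C)C(C)C | intermediate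
16 | (1R,3E)-1-[(2R,3R)-3-[(1S,2S)-1-hydroxy-2-(propan-2-yl)but-3-en-1-yl]-2-methyloxiran-2-yl]-4-iodopent-3-en-1-yl (2Z)-2-methylbut-2-enoate | C/C=C(/C)C(=O)O[C@H](C/C=C(\C)I)[C@@]1(C)O[C@@H]1[C@@H](O)[C@H](C=C)C(C)C | intermediate
17 | (1R,3E)-1-[(2R,3R)-3-[(1S,2S)-1-acetoxy-2-(propan-2-yl)but-3-en-1-yl]-2-methyloxiran-2-yl]-4-iodopent-3-en-1-yl (2Z)-2-methylbut-2-enoate | C/C=C(/C)C(=O)O[C@H](C/C=C(\C)I)[C@@]1(C)O[C@@H]1[C@@H](OC(C)=O)[C@H](C=C)C(C)C | intermediate
18 | B-alkyl-9-BBN adduct of 17 (9-borabicyclo[3.3.1]nonan-9-yl on the former terminal vinyl carbon; all stereocenters as in 17) | C/C=C(/C)C(=O)O[C@H](C/C=C(\C)I)[C@@]1(C)O[C@@H]1[C@@H](OC(C)=O)[C@H](CCB2C3CCCC2CCC3)C(C)C | intermediate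
19 | (1R,2R,4E,8R,9S,10R)-9-acetoxy-1,5-dimethyl-8-(propan-2-yl)-11-oxabicyclo[8.1.0]undec-4-en-2-yl (2Z)-2-methylbut-2-enoate | C/C=C(/C)C(=O)O[C@@H]1C/C=C(\C)CC[C@H](C(C)C)[C@H](OC(C)=O)[C@H]2O[C@@]21C | target

**Step count:** 11 steps in total. Longest linear sequence: 10 steps (steps 1–6 and 8–11; step 7 is a one-step side branch).

**The three steps most likely to fail**

Step 11 (the proposed new ring closure) risks oligomerisation or protodehalogenation instead of closing the strained ten-membered ring. The fallback sets out from 17 and returns at 19, closing the ring by olefin metathesis at a bond whose geometry does not matter. Suzuki–Miyaura vinylation of the vinyl iodide (vinylboronic acid pinacol ester, Pd(PPh3)4, aq K3PO4, THF, 50 °C) gives the seco triene with a (3E)-4-methylhexa-3,5-dienyl chain, F1. Diene–ene ring-closing metathesis (second-generation Hoveyda–Grubbs catalyst, toluene, 1 mM, 60 °C) joins the two terminal vinyl groups to the macrocyclic 4,6-diene F2. Diimide reduction (2-nitrobenzenesulfonyl hydrazide, Et3N, CH2Cl2, rt) then saturates only the new disubstituted olefin, leaving the trisubstituted ring olefin and the angelate, and gives 19.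

Step 2 uses an α-substituted allenylboronate, which is less precedented in phosphoric acid catalysis and may react slowly or with low ee. The fallback sets out from 3 and 2 and returns at 5, moving the asymmetric induction from C–C bond formation to a ketone reduction. Uncatalysed allenylboration (toluene, 40 °C) gives the racemic homopropargylic alcohol F3. Dess–Martin periodinane with NaHCO3 in CH2Cl2 gives the enone (2E)-3-methyl-4-oxooct-2-en-6-yn-1-yl acetate F4. Corey–Bakshi–Shibata reduction ((S)-Me-CBS oxazaborolidine 20 mol%, catecholborane, toluene, −78 °C; the alkenyl group is the large substituent) returns (4R)-alcohol 5.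

Step 8 may give lower ee or anti selectivity because of the bulky γ-isopropyl group on a functionalised enal. The fallback sets out from 10 and returns at 15, switching from Brønsted-acid/boron to chiral Lewis-base/silicon catalysis, which is established for conjugated aldehydes. The reagent (E)-trichloro(4-methylpent-2-en-1-yl)silane F5 is made from (E)-1-chloro-4-methylpent-2-ene with HSiCl3, CuCl and iPr2NEt in Et2O. It is added to 10 with a 2,2'-bipyrrolidine-derived Denmark bisphosphoramide (5 mol%, the enantiomer giving Si-face attack) and iPr2NEt in CH2Cl2 at −78 °C. The closed chair at hexacoordinate silicon again converts the E reagent into the anti adduct, and aqueous NaHCO3 work-up gives 15.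

**Further compounds**
F1 | step 11 | (1R,3E)-1-[(2R,3R)-3-[(1S,2S)-1-acetoxy-2-(propan-2-yl)but-3-en-1-yl]-2-methyloxiran-2-yl]-4-methylhexa-3,5-dien-1-yl (2Z)-2-methylbut-2-enoate | C/C=C(/C)C(=O)O[C@H](C/C=C(\C)C=C)[C@@]1(C)O[C@@H]1[C@@H](OC(C)=O)[C@H](C=C)C(C)C
F2 | step 11 | (1R,2R,4E,6Z,8S,9S,10R)-9-acetoxy-1,5-dimethyl-8-(propan-2-yl)-11-oxabicyclo[8.1.0]undeca-4,6-dien-2-yl (2Z)-2-methylbut-2-enoate | C/C=C(/C)C(=O)O[C@@H]1C/C=C(\C)/C=C\[C@H](C(C)C)[C@H](OC(C)=O)[C@H]2O[C@@]21C
F3 | step 2 | racemic (2E)-4-hydroxy-3-methyloct-2-en-6-yn-1-yl acetate | CC#CCC(O)/C(C)=C/COC(C)=O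
F4 | step 2 | (2E)-3-methyl-4-oxooct-2-en-6-yn-1-yl acetate | CC#CCC(=O)/C(C)=C/COC(C)=O
F5 | step 8 | (E)-trichloro(4-methylpent-2-en-1-yl)silane | CC(C)/C=C/C[Si](Cl)(Cl)Cl
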